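## Retrosynthetic overview

1. Target ⇒ (one flask) the free salicylaldehyde that already carries the (S)-2-hydroxypropyl chain + a 6-[(2R)-2-silyloxypropyl]-4-hydroxy-2-pyrone: Knoevenagel at pyrone C3, translactonisation by the ortho-phenol (pyrone ring opens, coumarin lactone closes), then acid desilylation and cyclodehydration (dihydropyranone closes).
2. Salicylaldehyde ⇒ 2,4-bis(MOM-oxy)-3,5-dimethylbenzaldehyde + (S)-propylene oxide by α-amino-alkoxide-directed ortho-lithiation; the aldehyde ⇒ 2-methylresorcinol by two OMOM-directed lithiations (MeI, then DMF).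
3. Pyrone ⇒ TBS ether of methyl (R)-3-hydroxybutanoate + methyl acetoacetate dianion (Claisen), then DBU lactonisation.
4. Ring order: benzene ring bought; 2-pyrone ring made and later sacrificed; coumarin lactone and dihydropyranone rings both closed in the last operation. Both stereocentres come from the chiral pool.

Assumption: compound 13 is written as the open hydroxy aldehyde; it equilibrates with its lactol (3S)-3,5,7-trimethyl-3,4-dihydro-1H-isochromene-1,6,8-triol, and either form enters step 8.

## Route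

Step 1
Reactants: 1 2-methylresorcinol (2-methylbenzene-1,3-diol)
Product: 2 1,3-bis(methoxymethoxy)-2-methylbenzene
Conditions: NaH (2.5 eq), MOMCl (2.4 eq), DMF, 0 °C → rt
Reagents that add atoms: chloromethyl methyl ether (MOMCl), COCCl
Why: Williamson-type O-alkylation of both phenoxides by the reactive α-chloro ether (MOM protection), which also installs the ortho-directing groups for steps 2 and 3.

Step 2
Reactants: 2 1,3-bis(methoxymethoxy)-2-methylbenzene
Product: 4 1,3-bis(methoxymethoxy)-2,4-dimethylbenzene, via aryllithium 3 (not isolated)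
Conditions: n-BuLi (1.1 eq), TMEDA, THF, 0 °C, 1 h; MeI, –78 °C → rt
Reagents that add atoms: iodomethane (MeI), CI
Why: Directed ortho-metalation: the OMOM groups steer n-BuLi to C4 (C4 and C6 are equivalent, C5 has no directing neighbour) and MeI methylates the aryllithium.

Step 3
Reactants: 4 1,3-bis(methoxymethoxy)-2,4-dimethylbenzene
Product: 7 2,4-bis(methoxymethoxy)-3,5-dimethylbenzaldehyde, via aryllithium 5 (not isolated), via lithium hemiaminal alkoxide 6 (not isolated)
Conditions: n-BuLi (1.2 eq), TMEDA, THF, 0 °C, 1 h; DMF, –78 → 0 °C; H2O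
Reagents that add atoms: N,N-dimethylformamide (DMF), CN(C)C=O
Why: Second directed ortho-metalation: only the C1 OMOM group still has a free ortho C–H (C6), so lithiation is regiospecific and DMF formylates the aryllithium (Bouveault-type formylation).

Step 4
Reactants: 7 2,4-bis(methoxymethoxy)-3,5-dimethylbenzaldehyde; 8 (S)-propylene oxide [(2S)-2-methyloxirane]
Product: 13 2,4-dihydroxy-6-[(2S)-2-hydroxypropyl]-3,5-dimethylbenzaldehyde, via lithium amino alkoxide 9 (not isolated), via ortho-lithiated amino alkoxide 10 (not isolated), via dilithium dialkoxide 11 (not isolated), via bis-MOM hydroxy aldehyde 12 (not isolated)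
Conditions: LiN(Me)CH2CH2NMe2 (1.1 eq, from the amine + n-BuLi), THF, –20 °C; n-BuLi (3 eq), –20 °C, 16 h; 8 (5 eq), –20 °C → rt; then 3 M HCl, THF, 45 °C
Reagents that add atoms: none
Why: Comins-type directed ortho-metalation: the lithium α-amino alkoxide made in situ masks the aldehyde and steers n-BuLi to the only ring C–H left, the aryllithium opens the epoxide at its CH2 terminus (SN2) so the (S) centre of 8 enters the side chain unchanged, and aqueous HCl then releases the aldehyde and cleaves both MOM acetals.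

Step 5
Reactants: 14 methyl (3R)-3-hydroxybutanoate
Product: 15 methyl (3R)-3-[(tert-butyldimethylsilyl)oxy]butanoate
Conditions: TBSCl (1.2 eq), imidazole (2 eq), DMF, rt
Reagents that add atoms: tert-butyldimethylsilyl chloride (TBSCl), CC(C)(C)[Si](C)(C)Cl
Why: Imidazole-promoted O-silylation of the secondary alcohol; the C–O bond at the (R) centre is not touched.

Step 6
Reactants: 15 methyl (3R)-3-[(tert-butyldimethylsilyl)oxy]butanoate; 16 methyl acetoacetate
Product: 18 methyl (7R)-7-[(tert-butyldimethylsilyl)oxy]-3,5-dioxooctanoate, via acetoacetate dianion 17 (not isolated)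
Conditions: 16 (2.5 eq), LDA (5 eq), THF, 0 °C; 15 (1 eq), –78 → 0 °C; cold 1 M HCl to pH 4
Reagents that add atoms: none
Why: Claisen-type acylation of the γ-carbon of the acetoacetate dianion by the methyl ester (Huckin–Weiler reaction), with surplus dianion absorbing the acidic product proton; the silyloxy stereocentre is a spectator.

Step 7
Reactants: 18 methyl (7R)-7-[(tert-butyldimethylsilyl)oxy]-3,5-dioxooctanoate
Product: 19 6-[(2R)-2-[(tert-butyldimethylsilyl)oxy]propyl]-4-hydroxy-2H-pyran-2-one
Conditions: DBU (1.5 eq), toluene, 80 °C; 10% citric acid work-up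
Reagents that add atoms: none
Why: Base-mediated lactonisation: the C5 enolate oxygen of the 3,5-dioxo ester attacks the ester carbonyl and methanol is lost, giving the 4-hydroxy-2-pyrone whose C3 is the only nucleophilic carbon for step 8.

Step 8
Reactants: 13 2,4-dihydroxy-6-[(2S)-2-hydroxypropyl]-3,5-dimethylbenzaldehyde; 19 6-[(2R)-2-[(tert-butyldimethylsilyl)oxy]propyl]-4-hydroxy-2H-pyran-2-one
Product: 23 7-hydroxy-5-[(2S)-2-hydroxypropyl]-6,8-dimethyl-3-[(2R)-2-methyl-4-oxo-3,4-dihydro-2H-pyran-6-yl]-2H-chromen-2-one (CNP0308039.1), via arylidene pyrandione 20 (not isolated), via silyloxy diketone 21 (not isolated), via hydroxy diketone 22 (not isolated)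
Conditions: 13:19 = 1:1, piperidine (0.2 eq), AcOH (0.2 eq), MeCN, 60 °C; then TsOH·H2O (0.5 eq), 50 °C, same flask
Reagents that add atoms: none
Why: Proposed new method: amine-catalysed Knoevenagel condensation of pyrone C3 with the aldehyde form of 13 gives arylidene 20, whose ortho-phenol attacks the pyrone C2 carbonyl and expels the C6 enolate (translactonisation), closing the coumarin lactone and unveiling β-diketone 21; acid then removes the TBS group and the freed alcohol adds to the ketone next to the coumarin and dehydrates to the dihydropyranone, with no bond to either stereocentre broken; the closest known reactions are the Knoevenagel/translactonisation of salicylaldehydes with 4-hydroxy-6-methyl-2-pyrone to 3-acetoacetylcoumarins and the acid cyclodehydration of δ-hydroxy-β-diketones to 2,3-dihydro-4H-pyran-4-ones.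

## Compound list

1 | 2-methylresorcinol (2-methylbenzene-1,3-diol) | Cc1c(O)cccc1O | starting material
2 | 1,3-bis(methoxymethoxy)-2-methylbenzene | COCOc1cccc(OCOC)c1C | intermediate
3 | [2,4-bis(methoxymethoxy)-3-methylphenyl]lithium (in situ) | [Li]c1ccc(OCOC)c(C)c1OCOC | intermediate
4 | 1,3-bis(methoxymethoxy)-2,4-dimethylbenzene | COCOc1ccc(C)c(OCOC)c1C | intermediate
5 | [2,4-bis(methoxymethoxy)-3,5-dimethylphenyl]lithium (in situ) | [Li]c1cc(C)c(OCOC)c(C)c1OCOC | intermediate
6 | lithium [2,4-bis(methoxymethoxy)-3,5-dimethylphenyl](dimethylamino)methanolate (in situ) | [Li]OC(N(C)C)c1cc(C)c(OCOC)c(C)c1OCOC | intermediate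
7 | 2,4-bis(methoxymethoxy)-3,5-dimethylbenzaldehyde | O=Cc1cc(C)c(OCOC)c(C)c1OCOC | intermediate
8 | (S)-propylene oxide, (2S)-2-methyloxirane | C[C@H]1CO1 | starting material
9 | lithium [2,4-bis(methoxymethoxy)-3,5-dimethylphenyl]{[2-(dimethylamino)ethyl](methyl)amino}methanolate (in situ; hemiaminal carbon not defined) | [Li]OC(N(C)CCN(C)C)c1cc(C)c(OCOC)c(C)c1OCOC | intermediate
10 | lithium {[2-(dimethylamino)ethyl](methyl)amino}[2-lithio-4,6-bis(methoxymethoxy)-3,5-dimethylphenyl]methanolate (in situ) | [Li]OC(N(C)CCN(C)C)c1c([Li])c(C)c(OCOC)c(C)c1OCOC | intermediate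
11 | dilithium salt of the epoxide-opened adduct, (2S)-1-[2-({[2-(dimethylamino)ethyl](methyl)amino}(oxido)methyl)-3,5-bis(methoxymethoxy)-4,6-dimethylphenyl]propan-2-olate (in situ) | [Li]OC(N(C)CCN(C)C)c1c(C[C@H](C)O[Li])c(C)c(OCOC)c(C)c1OCOC | intermediate
12 | 2-[(2S)-2-hydroxypropyl]-4,6-bis(methoxymethoxy)-3,5-dimethylbenzaldehyde (in situ) | O=Cc1c(OCOC)c(C)c(OCOC)c(C)c1C[C@H](C)O | intermediate
13 | 2,4-dihydroxy-6-[(2S)-2-hydroxypropyl]-3,5-dimethylbenzaldehyde (in equilibrium with its lactol) | O=Cc1c(O)c(C)c(O)c(C)c1C[C@H](C)O | intermediate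
14 | methyl (3R)-3-hydroxybutanoate | C[C@@H](O)CC(=O)OC | starting material
15 | methyl (3R)-3-[(tert-butyldimethylsilyl)oxy]butanoate | C[C@@H](O[Si](C)(C)C(C)(C)C)CC(=O)OC | intermediate
16 | methyl acetoacetate | COC(=O)CC(C)=O | starting material
17 | dilithio dianion of methyl acetoacetate (in situ) | COC(=O)C=C(C[Li])O[Li] | intermediate
18 | methyl (7R)-7-[(tert-butyldimethylsilyl)oxy]-3,5-dioxooctanoate | COC(=O)CC(=O)CC(=O)C[C@@H](C)O[Si](C)(C)C(C)(C)C | intermediate
19 | 6-[(2R)-2-[(tert-butyldimethylsilyl)oxy]propyl]-4-hydroxy-2H-pyran-2-one | C[C@H](Cc1cc(O)cc(=O)o1)O[Si](C)(C)C(C)(C)C | intermediate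
20 | 3-({2,4-dihydroxy-6-[(2S)-2-hydroxypropyl]-3,5-dimethylphenyl}methylidene)-6-[(2R)-2-[(tert-butyldimethylsilyl)oxy]propyl]-2H-pyran-2,4(3H)-dione (in situ; alkene geometry not defined) | C[C@H](O)Cc1c(C)c(O)c(C)c(O)c1C=C1C(=O)C=C(C[C@@H](C)O[Si](C)(C)C(C)(C)C)OC1=O | intermediate
21 | 3-[(5R)-5-[(tert-butyldimethylsilyl)oxy]-3-oxohexanoyl]-7-hydroxy-5-[(2S)-2-hydroxypropyl]-6,8-dimethyl-2H-chromen-2-one (in situ) | Cc1c(O)c(C)c2oc(=O)c(C(=O)CC(=O)C[C@@H](C)O[Si](C)(C)C(C)(C)C)cc2c1C[C@H](C)O | intermediate
22 | 7-hydroxy-3-[(5R)-5-hydroxy-3-oxohexanoyl]-5-[(2S)-2-hydroxypropyl]-6,8-dimethyl-2H-chromen-2-one (in situ) | Cc1c(O)c(C)c2oc(=O)c(C(=O)CC(=O)C[C@@H](C)O)cc2c1C[C@H](C)O | intermediate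
23 | 7-hydroxy-5-[(2S)-2-hydroxypropyl]-6,8-dimethyl-3-[(2R)-2-methyl-4-oxo-3,4-dihydro-2H-pyran-6-yl]-2H-chromen-2-one | Cc1c(O)c(C)c2oc(=O)c(C3=CC(=O)C[C@@H](C)O3)cc2c1C[C@H](C)O | target

## Step count and risks

Total step count: 8. Longest linear sequence: 5 (steps 1–4, then step 8); the second branch is steps 5–7.

Most likely to fail, first: step 8. The pyrone may add twice to the arylidene, the phenol may attack the ketone instead of the lactone carbonyl, or the side-chain alcohol may rest on coumarin C4 as an oxa-Michael adduct. The fallback makes the two rings one at a time and sets out from 18. TsOH·H2O in wet THF removes the silyl group and cyclodehydrates the δ-hydroxy-β-diketone to methyl [(2R)-2-methyl-4-oxo-3,4-dihydro-2H-pyran-6-yl]acetate F1. A buffered Knoevenagel condensation/lactonisation of F1 with 13 (piperidinium acetate, EtOH, 50 °C, kept mild to avoid retro-oxa-Michael racemisation) then closes only the coumarin ring and comes back to the route at 23.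

Second: step 4. The ring is electron-rich and lithiates slowly, and a hindered aryllithium must open the epoxide while surplus n-BuLi competes for it. The fallback changes both the directing group and the metal and sets out from 7. Condensation with N,N'-dimethylethylenediamine (toluene, 4 Å sieves) gives the isolable aminal 2-[2,4-bis(methoxymethoxy)-3,5-dimethylphenyl]-1,3-dimethylimidazolidine F2. Stoichiometric s-BuLi/TMEDA ortho-lithiation, transmetalation with MgBr2·OEt2 and CuI-catalysed opening of 8 give (2S)-1-[2-(1,3-dimethylimidazolidin-2-yl)-3,5-bis(methoxymethoxy)-4,6-dimethylphenyl]propan-2-ol F3. 3 M HCl in THF then hydrolyses the aminal and both MOM groups and comes back at 13.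

Third: step 6. The dianion may act as a base and expel silanolate from the β-silyloxy ester, or conversion may stall once the acidic product forms. The fallback replaces the Claisen and the lactonisation by acylketene chemistry and sets out from 15. MeNHOMe·HCl/i-PrMgCl (THF, –20 °C) gives (3R)-3-[(tert-butyldimethylsilyl)oxy]-N-methoxy-N-methylbutanamide F4. The lithium dienolate of commercial 2,2,6-trimethyl-4H-1,3-dioxin-4-one (LiHMDS, THF, –78 °C) is acylated at its methyl carbon by F4 to give 6-[(4R)-4-[(tert-butyldimethylsilyl)oxy]-2-oxopentyl]-2,2-dimethyl-4H-1,3-dioxin-4-one F5. Heating F5 in toluene at 110 °C expels acetone; the acylketene is captured by the enol oxygen and the sequence comes back at 19, bypassing 18.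

Further compounds
F1 | step 8 | methyl [(2R)-2-methyl-4-oxo-3,4-dihydro-2H-pyran-6-yl]acetate | COC(=O)CC1=CC(=O)C[C@@H](C)O1
F2 | step 4 | 2-[2,4-bis(methoxymethoxy)-3,5-dimethylphenyl]-1,3-dimethylimidazolidine | CN1CCN(C)C1c1cc(C)c(OCOC)c(C)c1OCOC
F3 | step 4 | (2S)-1-[2-(1,3-dimethylimidazolidin-2-yl)-3,5-bis(methoxymethoxy)-4,6-dimethylphenyl]propan-2-ol | CN1CCN(C)C1c1c(OCOC)c(C)c(OCOC)c(C)c1C[C@H](C)O
F4 | step 6 | (3R)-3-[(tert-butyldimethylsilyl)oxy]-N-methoxy-N-methylbutanamide | C[C@@H](O[Si](C)(C)C(C)(C)C)CC(=O)N(C)OC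
F5 | step 6 | 6-[(4R)-4-[(tert-butyldimethylsilyl)oxy]-2-oxopentyl]-2,2-dimethyl-4H-1,3-dioxin-4-one | C[C@@H](O[Si](C)(C)C(C)(C)C)CC(=O)CC1=CC(=O)OC(C)(C)O1
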